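**Plan**
Ring A is the dimethoxy-prenyl ring and ring B the oxygenated ring (C1' bridge, C2' OMe, C3' OH, C4' OAc); Ca and Cb are the bridge carbons on ring A and ring B.
Retrosynthesis: the C4' acetate and the C2' O-methyl are removed first; then Cb–C1' and C2'–O are cut together across a C1'–C2' aryne; the prenyl–ring A bond is cut last.
Enabling feature: on ring B the bridge carbon C1' and the methoxy-bearing C2' are adjacent and C2' is flanked by the C3' oxygen, so a C1'–C2' aryne polarised by a C3' MOM ether takes carbon at C1' and then oxygen at C2'.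
Forward: the ring A bromide is made in three steps (acid reduction, dianion prenylation between the methoxy groups, Appel bromination). The ring B fluoride is made in three steps from 4-fluoro-2-hydroxybenzaldehyde, which delivers the C3' oxygen as a MOM ether and the C4' oxygen as a TIPS ether, already differentiated.
The fragments are joined in step 7; O-methylation, one-pot desilylation–acetylation and MOM cleavage finish. No ring is formed, since both benzene rings are bought.
Stereochemistry: the target has no stereocentre and no stereogenic double bond, so nothing has to be set.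

Key step: step 7

Remark: the two ring B oxygens carry different protecting groups so that the acetate is placed on a single free hydroxyl and not by selective acylation of a catechol.

**Step 1**
Reactants: 1 (3,5-dimethoxyphenyl)acetic acid
Product: 2 2-(3,5-dimethoxyphenyl)ethanol
Conditions: LiAlH4, THF, 0 °C → reflux; then H2O, aq NaOH
Reagents that add atoms: none
Why: Hydride reduction of a carboxylic acid to the primary alcohol with LiAlH4; the aryl methyl ethers are inert.

**Step 2**
Reactants: 2 2-(3,5-dimethoxyphenyl)ethanol; 3 prenyl bromide (1-bromo-3-methylbut-2-ene)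
Product: 5 2-[3,5-dimethoxy-4-(3-methylbut-2-enyl)phenyl]ethanol, via dilithio alkoxide 4 (not isolated)
Conditions: n-BuLi (2.2 equiv), TMEDA, THF, 0 °C → rt; CuBr·SMe2 (10 mol %), then 3, −78 → 0 °C; then H2O
Reagents that add atoms: none
Why: Directed ortho-metalation: after O-deprotonation the second equivalent of n-BuLi lithiates the carbon flanked by both methoxy groups, and copper-catalysed allylic substitution at the primary carbon of prenyl bromide should outrun O-alkylation of the aggregated lithium alkoxide at low temperature.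

**Step 3**
Reactants: 5 2-[3,5-dimethoxy-4-(3-methylbut-2-enyl)phenyl]ethanol
Product: 6 5-(2-bromoethyl)-1,3-dimethoxy-2-(3-methylbut-2-enyl)benzene
Conditions: CBr4, PPh3, CH2Cl2, 0 °C → rt
Reagents that add atoms: carbon tetrabromide, BrC(Br)(Br)Br
Why: Appel reaction of a primary alcohol under neutral conditions, which leave the prenyl olefin and the electron-rich arene untouched.

**Step 4**
Reactants: 7 4-fluoro-2-hydroxybenzaldehyde
Product: 8 4-fluoro-2-(methoxymethoxy)benzaldehyde
Conditions: MOMCl, i-Pr2NEt, CH2Cl2, 0 °C → rt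
Reagents that add atoms: chloromethyl methyl ether, COCCl
Why: O-alkylation of the phenol (Williamson-type acetal formation) with a non-nucleophilic base installs the group that later directs lithiation and polarises the aryne.

**Step 5**
Reactants: 8 4-fluoro-2-(methoxymethoxy)benzaldehyde
Product: 10 4-fluoro-2-(methoxymethoxy)phenol, via aryl formate 9 (not isolated)
Conditions: mCPBA, CH2Cl2, 0 °C → rt; then Et3N (cat.), MeOH, rt
Reagents that add atoms: 3-chloroperbenzoic acid, OOC(=O)c1cccc(Cl)c1
Why: Baeyer–Villiger (Dakin-type) oxidation in which the alkoxy-substituted aryl group migrates to give formate 9, which is methanolysed in the same flask; this places the future C4' oxygen para to fluorine.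

**Step 6**
Reactants: 10 4-fluoro-2-(methoxymethoxy)phenol
Product: 11 [4-fluoro-2-(methoxymethoxy)phenoxy]tri(propan-2-yl)silane
Conditions: TIPSCl, imidazole, DMF, rt
Reagents that add atoms: chlorotri(propan-2-yl)silane, CC(C)[Si](Cl)(C(C)C)C(C)C
Why: Imidazole-promoted silylation of the phenol gives a bulky, non-coordinating ether that tolerates organolithium and Grignard reagents and is later cleaved by fluoride while the MOM ether stays.

**Step 7**
Reactants: 6 5-(2-bromoethyl)-1,3-dimethoxy-2-(3-methylbut-2-enyl)benzene; 11 [4-fluoro-2-(methoxymethoxy)phenoxy]tri(propan-2-yl)silane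
Product: 17 6-{2-[3,5-dimethoxy-4-(3-methylbut-2-enyl)phenyl]ethyl}-2-(methoxymethoxy)-3-{[tri(propan-2-yl)silyl]oxy}phenol, via Grignard reagent 12 (not isolated), via aryllithium 13 (not isolated), via aryne 14 (not isolated), via arylmagnesium bromide 15 (not isolated), via dimethyl arylboronate 16 (not isolated)
Conditions: (a) 6, Mg, THF, rt → 45 °C (gives 12); (b) 11, n-BuLi (1.0 equiv), THF, −78 °C; (c) 12 (1.5 equiv) added at −78 °C, then → rt; (d) B(OMe)3, −78 °C → rt; (e) 30% H2O2, aq NaHCO3, 0 °C → rt
Reagents that add atoms: hydrogen peroxide, OO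
Why: n-BuLi removes the proton of 11 flanked by fluorine and the MOM ether to give aryllithium 13, which loses LiF on warming to the 3-alkoxyaryne 14; Grignard reagent 12 adds its carbon to the aryne carbon remote from the MOM ether (Cb–C1' bond) and leaves arylmagnesium 15 at C2', which B(OMe)3 converts to boronate 16 and H2O2 oxidises to the phenol (C2'–O bond). The closest known reaction type is the regioselective addition of Grignard and organolithium reagents to 3-alkoxyarynes generated by ortho-lithiation and halide loss, with electrophilic trapping of the aryl metal, here by the standard borylation–oxidation of an aryl Grignard reagent. No ring is closed and no stereocentre is formed, so no mode of closure and no stereocontrol element is involved. Site-selective lithiation is secured by the combined acidifying effect of fluorine and the MOM ether on the one CH between them, while the bulky TIPS ether does not direct metalation to its own side. Regioselective addition to the unsymmetrical aryne is secured by the inductive pull and magnesium chelation of the C3' MOM ether, which send the nucleophile to the distal carbon and the metal next to oxygen. An excess of 12 should keep the aryne from being captured by 13, and unreacted 12 is expected to end as alcohol 5 after the oxidative work-up, from which it can be recycled through step 3.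

**Step 8**
Reactants: 17 6-{2-[3,5-dimethoxy-4-(3-methylbut-2-enyl)phenyl]ethyl}-2-(methoxymethoxy)-3-{[tri(propan-2-yl)silyl]oxy}phenol
Product: 18 (4-{2-[3,5-dimethoxy-4-(3-methylbut-2-enyl)phenyl]ethyl}-3-methoxy-2-(methoxymethoxy)phenoxy)tri(propan-2-yl)silane
Conditions: NaH, MeI, THF–DMF, 0 °C → rt
Reagents that add atoms: iodomethane, CI
Why: Williamson ether synthesis on the only free hydroxyl; the non-nucleophilic base should leave the aryl silyl ether and the MOM ether intact.

**Step 9**
Reactants: 18 (4-{2-[3,5-dimethoxy-4-(3-methylbut-2-enyl)phenyl]ethyl}-3-methoxy-2-(methoxymethoxy)phenoxy)tri(propan-2-yl)silane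
Product: 20 4-{2-[3,5-dimethoxy-4-(3-methylbut-2-enyl)phenyl]ethyl}-3-methoxy-2-(methoxymethoxy)phenyl acetate, via tetrabutylammonium phenoxide 19 (not isolated)
Conditions: TBAF, THF, 0 °C; then Ac2O, 0 °C → rt
Reagents that add atoms: acetic anhydride, CC(=O)OC(C)=O
Why: Fluoride-induced cleavage of the aryl silyl ether gives phenoxide 19, which is acylated in the same flask (nucleophilic acyl substitution); the neighbouring oxygen is still a MOM ether, so the acetate cannot end up on the wrong oxygen.

**Step 10**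
Reactants: 20 4-{2-[3,5-dimethoxy-4-(3-methylbut-2-enyl)phenyl]ethyl}-3-methoxy-2-(methoxymethoxy)phenyl acetate
Product: 22 4-{2-[3,5-dimethoxy-4-(3-methylbut-2-enyl)phenyl]ethyl}-2-hydroxy-3-methoxyphenyl acetate (CNP0143232.0), via aryl trimethylsilyl ether 21 (not isolated)
Conditions: TMSOTf, 2,2'-bipyridyl, CH2Cl2, 0 °C → rt; then H2O
Reagents that add atoms: none
Why: Lewis-acid-mediated acetal cleavage with TMSOTf buffered by 2,2'-bipyridyl converts the aryl MOM ether to silyl ether 21, which is hydrolysed on neutral aqueous work-up; these non-protic conditions should spare the aryl acetate, the prenyl olefin and the methyl ethers.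

**Compound list**
1 | (3,5-dimethoxyphenyl)acetic acid | COc1cc(CC(=O)O)cc(OC)c1 | starting material
2 | 2-(3,5-dimethoxyphenyl)ethanol | COc1cc(CCO)cc(OC)c1 | intermediate
3 | prenyl bromide (1-bromo-3-methylbut-2-ene) | CC(C)=CCBr | starting material
4 | lithium 2-(4-lithio-3,5-dimethoxyphenyl)ethoxide | [Li]OCCc1cc(OC)c([Li])c(OC)c1 | intermediate
5 | 2-[3,5-dimethoxy-4-(3-methylbut-2-enyl)phenyl]ethanol | COc1cc(CCO)cc(OC)c1CC=C(C)C | intermediate
6 | 5-(2-bromoethyl)-1,3-dimethoxy-2-(3-methylbut-2-enyl)benzene | COc1cc(CCBr)cc(OC)c1CC=C(C)C | intermediate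
7 | 4-fluoro-2-hydroxybenzaldehyde | O=Cc1ccc(F)cc1O | starting material
8 | 4-fluoro-2-(methoxymethoxy)benzaldehyde | COCOc1cc(F)ccc1C=O | intermediate
9 | 4-fluoro-2-(methoxymethoxy)phenyl formate | COCOc1cc(F)ccc1OC=O | intermediate
10 | 4-fluoro-2-(methoxymethoxy)phenol | COCOc1cc(F)ccc1O | intermediate
11 | [4-fluoro-2-(methoxymethoxy)phenoxy]tri(propan-2-yl)silane | COCOc1cc(F)ccc1O[Si](C(C)C)(C(C)C)C(C)C | intermediate
12 | {2-[3,5-dimethoxy-4-(3-methylbut-2-enyl)phenyl]ethyl}magnesium bromide | COc1cc(CC[Mg]Br)cc(OC)c1CC=C(C)C | intermediate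
13 | [6-fluoro-2-(methoxymethoxy)-3-{[tri(propan-2-yl)silyl]oxy}phenyl]lithium | COCOc1c([Li])c(F)ccc1O[Si](C(C)C)(C(C)C)C(C)C | intermediate
14 | 3-(methoxymethoxy)-4-{[tri(propan-2-yl)silyl]oxy}benzyne | COCOC1=C(O[Si](C(C)C)(C(C)C)C(C)C)C=CC#C1 | intermediate
15 | (6-{2-[3,5-dimethoxy-4-(3-methylbut-2-enyl)phenyl]ethyl}-2-(methoxymethoxy)-3-{[tri(propan-2-yl)silyl]oxy}phenyl)magnesium bromide | COCOc1c([Mg]Br)c(CCc2cc(OC)c(CC=C(C)C)c(OC)c2)ccc1O[Si](C(C)C)(C(C)C)C(C)C | intermediate
16 | dimethyl (6-{2-[3,5-dimethoxy-4-(3-methylbut-2-enyl)phenyl]ethyl}-2-(methoxymethoxy)-3-{[tri(propan-2-yl)silyl]oxy}phenyl)boronate | COCOc1c(B(OC)OC)c(CCc2cc(OC)c(CC=C(C)C)c(OC)c2)ccc1O[Si](C(C)C)(C(C)C)C(C)C | intermediate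
17 | 6-{2-[3,5-dimethoxy-4-(3-methylbut-2-enyl)phenyl]ethyl}-2-(methoxymethoxy)-3-{[tri(propan-2-yl)silyl]oxy}phenol | COCOc1c(O)c(CCc2cc(OC)c(CC=C(C)C)c(OC)c2)ccc1O[Si](C(C)C)(C(C)C)C(C)C | intermediate
18 | (4-{2-[3,5-dimethoxy-4-(3-methylbut-2-enyl)phenyl]ethyl}-3-methoxy-2-(methoxymethoxy)phenoxy)tri(propan-2-yl)silane | COCOc1c(OC)c(CCc2cc(OC)c(CC=C(C)C)c(OC)c2)ccc1O[Si](C(C)C)(C(C)C)C(C)C | intermediate
19 | tetrabutylammonium 4-{2-[3,5-dimethoxy-4-(3-methylbut-2-enyl)phenyl]ethyl}-3-methoxy-2-(methoxymethoxy)phenolate | COCOc1c(OC)c(CCc2cc(OC)c(CC=C(C)C)c(OC)c2)ccc1[O-].CCCC[N+](CCCC)(CCCC)CCCC | intermediate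
20 | 4-{2-[3,5-dimethoxy-4-(3-methylbut-2-enyl)phenyl]ethyl}-3-methoxy-2-(methoxymethoxy)phenyl acetate | COCOc1c(OC)c(CCc2cc(OC)c(CC=C(C)C)c(OC)c2)ccc1OC(C)=O | intermediate
21 | 4-{2-[3,5-dimethoxy-4-(3-methylbut-2-enyl)phenyl]ethyl}-3-methoxy-2-[(trimethylsilyl)oxy]phenyl acetate | COc1c(CCc2cc(OC)c(CC=C(C)C)c(OC)c2)ccc(OC(C)=O)c1O[Si](C)(C)C | intermediate
22 | 4-{2-[3,5-dimethoxy-4-(3-methylbut-2-enyl)phenyl]ethyl}-2-hydroxy-3-methoxyphenyl acetate | COc1cc(CCc2ccc(OC(C)=O)c(O)c2OC)cc(OC)c1CC=C(C)C | target

**Totals**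
Total step count: 10. Longest linear sequence: 7 steps (steps 1–3 then 7–10; the ring B branch, steps 4–6 then 7–10, is equally long).

**Steps most likely to fail**

Step 7. The aryne may be captured by its own precursor aryllithium or by the product arylmagnesium instead of the alkyl Grignard reagent (oligomerisation), and the doubly ortho-substituted arylmagnesium may be protonated before it is borylated. The fallback avoids the aryne and sets out from bromide 6. Zinc insertion (Zn dust, LiCl, THF, 50 °C) would give {2-[3,5-dimethoxy-4-(3-methylbut-2-enyl)phenyl]ethyl}zinc bromide F1. Its partner would be made from commercial 4-bromo-2-hydroxybenzaldehyde by the operations of steps 4 to 6: MOM protection to 4-bromo-2-(methoxymethoxy)benzaldehyde F2, Baeyer–Villiger oxidation by way of 4-bromo-2-(methoxymethoxy)phenyl formate F3 to 4-bromo-2-(methoxymethoxy)phenol F4, and silylation to [4-bromo-2-(methoxymethoxy)phenoxy]tri(propan-2-yl)silane F5. Negishi coupling of F1 with F5 (Pd(OAc)2, SPhos, THF, 50 °C) would give (4-{2-[3,5-dimethoxy-4-(3-methylbut-2-enyl)phenyl]ethyl}-2-(methoxymethoxy)phenoxy)tri(propan-2-yl)silane F6. Directed ortho-lithiation (s-BuLi, TMEDA, THF, −78 °C) at the only free position beside the MOM ether would give (6-{2-[3,5-dimethoxy-4-(3-methylbut-2-enyl)phenyl]ethyl}-2-(methoxymethoxy)-3-{[tri(propan-2-yl)silyl]oxy}phenyl)lithium F7, and B(OMe)3 would convert it to boronate 16, where the route is rejoined and H2O2 gives 17.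

Step 2. Ring lithiation of the aggregated, poorly soluble lithium alkoxide may stay incomplete, and the alkoxide oxygen may be allylated in competition with carbon. The fallback removes the alkoxide altogether and sets out from alcohol 2. Silylation (TBSCl, imidazole, DMF) would give tert-butyl[2-(3,5-dimethoxyphenyl)ethoxy]dimethylsilane F8. Lithiation (n-BuLi, THF, 0 °C → rt) would give {4-[2-(tert-butyldimethylsilyloxy)ethyl]-2,6-dimethoxyphenyl}lithium F9, and copper-catalysed coupling with 3 (CuBr·SMe2, −78 → 0 °C) would give tert-butyl{2-[3,5-dimethoxy-4-(3-methylbut-2-enyl)phenyl]ethoxy}dimethylsilane F10. TBAF in THF would then return to alcohol 5.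

Step 10. The acetate may be lost, or may migrate to the hydroxyl that is unveiled next to it, during MOM cleavage or work-up. The fallback makes acetylation the last operation and sets out from silyl ether 18. The MOM ether would be cleaved first (HCl, MeOH, 40 °C, conditions that prenylated arenes without an ortho hydroxyl are known to tolerate) to give 3-{2-[3,5-dimethoxy-4-(3-methylbut-2-enyl)phenyl]ethyl}-2-methoxy-6-{[tri(propan-2-yl)silyl]oxy}phenol F11. Desilylation (TBAF, AcOH, THF) would give 4-{2-[3,5-dimethoxy-4-(3-methylbut-2-enyl)phenyl]ethyl}-3-methoxybenzene-1,2-diol F12, handled under argon. Kinetic acetylation (Ac2O 1.0 equiv, 2,4,6-collidine, CH2Cl2, −40 °C) should favour the less hindered hydroxyl para to the bridge, because the C3' hydroxyl is flanked by the methoxy group, and so give target 22.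

**Further compounds**
F1 | step 7 | {2-[3,5-dimethoxy-4-(3-methylbut-2-enyl)phenyl]ethyl}zinc bromide | COc1cc(CC[Zn]Br)cc(OC)c1CC=C(C)C
F2 | step 7 | 4-bromo-2-(methoxymethoxy)benzaldehyde | COCOc1cc(Br)ccc1C=O
F3 | step 7 | 4-bromo-2-(methoxymethoxy)phenyl formate | COCOc1cc(Br)ccc1OC=O
F4 | step 7 | 4-bromo-2-(methoxymethoxy)phenol | COCOc1cc(Br)ccc1O
F5 | step 7 | [4-bromo-2-(methoxymethoxy)phenoxy]tri(propan-2-yl)silane | COCOc1cc(Br)ccc1O[Si](C(C)C)(C(C)C)C(C)C
F6 | step 7 | (4-{2-[3,5-dimethoxy-4-(3-methylbut-2-enyl)phenyl]ethyl}-2-(methoxymethoxy)phenoxy)tri(propan-2-yl)silane | COCOc1cc(CCc2cc(OC)c(CC=C(C)C)c(OC)c2)ccc1O[Si](C(C)C)(C(C)C)C(C)C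
F7 | step 7 | (6-{2-[3,5-dimethoxy-4-(3-methylbut-2-enyl)phenyl]ethyl}-2-(methoxymethoxy)-3-{[tri(propan-2-yl)silyl]oxy}phenyl)lithium | COCOc1c([Li])c(CCc2cc(OC)c(CC=C(C)C)c(OC)c2)ccc1O[Si](C(C)C)(C(C)C)C(C)C
F8 | step 2 | tert-butyl[2-(3,5-dimethoxyphenyl)ethoxy]dimethylsilane | COc1cc(CCO[Si](C)(C)C(C)(C)C)cc(OC)c1
F9 | step 2 | {4-[2-(tert-butyldimethylsilyloxy)ethyl]-2,6-dimethoxyphenyl}lithium | COc1cc(CCO[Si](C)(C)C(C)(C)C)cc(OC)c1[Li]
F10 | step 2 | tert-butyl{2-[3,5-dimethoxy-4-(3-methylbut-2-enyl)phenyl]ethoxy}dimethylsilane | COc1cc(CCO[Si](C)(C)C(C)(C)C)cc(OC)c1CC=C(C)C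
F11 | step 10 | 3-{2-[3,5-dimethoxy-4-(3-methylbut-2-enyl)phenyl]ethyl}-2-methoxy-6-{[tri(propan-2-yl)silyl]oxy}phenol | COc1c(CCc2cc(OC)c(CC=C(C)C)c(OC)c2)ccc(O[Si](C(C)C)(C(C)C)C(C)C)c1O
F12 | step 10 | 4-{2-[3,5-dimethoxy-4-(3-methylbut-2-enyl)phenyl]ethyl}-3-methoxybenzene-1,2-diol | COc1c(CCc2cc(OC)c(CC=C(C)C)c(OC)c2)ccc(O)c1O
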